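A count holds through the earlier runs: one Z that ends as J costs one E, and one that ends as D costs one L. In the dawn run J stands at 3.4% of the Z charged against an E charge of 3.35%, in the dusk run at 7.6% against 7.50%, and D in the dawn run reaches 80.2% against an L charge of 80.0%.

| setting | dawn | dusk | spring | flask |
|---|---|---|---|---|
| Z | 20 mM | 20 mM | 20 mM | 20 mM |
| L | 16 mM | 16 mM | 24 mM | 16.0 mM |
| E | 0.67 mM | 1.5 mM | 1 mM | 1.00 mM |
| Q | 0.40 mM | 0.40 mM | 0.40 mM | 0.40 mM |
| remark | run made earlier | run made earlier | run made earlier |  |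
| time |  |  |  | 50 min |

- dawn (time / min: D / %, J / %): 8.00: 68.2, 3.5; 15.0: 75.9, 2.7; 25.0: 78.6, 3.3; 30.0: 78.7, 3.6; 40.0: 79.9, 3.7; 50.0: 79.9, 3.4; 60.0: 80.2, 3.9
- dusk (time / min: D / %, J / %): 8.00: 66.4, 7.6; 15.0: 74.2, 7.2; 25.0: 78.1, 7.3; 30.0: 78.5, 7.6; 40.0: 79.2, 7.6; 50.0: 79.5, 7.6; 60.0: 80.1, 7.0
- spring (time / min: D / %, J / %): 5.00: 76.5, 5.4; 15.0: 92.5, 5.6; 30.0: 94.4, 4.7; 40.0: 95.5, 4.4; 60.0: 94.7, 5.1

(standard deviation of a reading: 0.3 percentage points)



- share of D in D plus J at 8.0 s
- share of D in D plus J at 50 min

In the flask L is 80.0% of the Z charge and E is 5.00%, together 85.0%, so a Z molecule that reaches D or J has a chance of D equal to the L fraction over the sum of the two fractions, and this end share comes to 94.1%.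

Two chemists part over 8.0 s. The first holds that Z and L give D and J side by side in a fixed proportion, a selectivity factor, so he carries the end share of 94.1% back to 8.0 s. The second, whom I join, answers that in the dawn run D gains 12 percentage points after 8.00 min while J moves by 0.4 points, close to the scatter of 0.3 points. The spring share is also lower at 5.00 min, at 93.4%, than at 60.0 min, at 94.9%, so J runs ahead of D early, by an amount at 8.0 s that I can't read from these samples.

The forecast takes the second side, with 67% (48% to 93%) at 8.0 s and 94.1% (93.6% to 94.6%) at 50 min, on the ground that “E is titrated one-to-one into J”.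

The flask gives 63.8% at 8.0 s, lower than the 95.5% from a fit of the side-by-side picture to the runs, and 94.1% at 50 min, the end share as reckoned. The first chemist's figure of 94.1% has its region late: with E at 0% at 25.0 min, the share in the flask already stands at 94.0%.

    Z + Q → Q + G (k = 74.0 M⁻¹ s⁻¹)
    L + Q + G → Q + D (k = 1200 M⁻² s⁻¹)
    G + E → J (k = 4.50 M⁻¹ s⁻¹)

Charged with 0.25 mM of E, the neighbour flask has E at 1.25% of the Z charge and L as before, so its end share reckons to 98.5%. That neighbour flask gives 98.5% at 50 min, with D at 79.9% and J at 1.25%.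

The runs stem from a simulated flask for substances that don't exist, and the scatter is random.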